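**Assumptions.** Decalin carbons are numbered C1–C10 as in the target: C4 gem-dimethyl, C8-methyl (C17), C10-methyl (C20), side chain C11–C22. The target SMILES has the natural 5α,9α,10β decalin configuration and a (R)-C21 carbinol. Only (R)-carvone fits the decalin configuration. Facial assignments for the Weitz–Scheffer epoxidation and the Luche reduction are reasoned from steroid/terpenoid precedent, not checked against specific literature.

## Retrosynthetic overview
- Target 29 comes from acetonide 28 by final hydrolysis. 28 comes from a Negishi C12–C13 coupling of the decalinyl-ethylzinc derived from 14 with (E,E)-dienyl iodide 27.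
- 27 is built from (R)-2-hydroxy-4-phenylbutanoate 15, which sets C21; the phenyl ring serves as a masked CO2H. Two Zr-catalysed carboalumination/iodinations make the E-trisubstituted alkenes.
- 14 carries the key step: a Johnson–Claisen [3,3] rearrangement of a Δ8-7β-allylic alcohol, forming the C9–C11 bond and Δ7 in one step. The allylic alcohol comes from a Wharton 1,3-transposition of a carvone-derived enone.
- Ring B is (R)-carvone (C5). C10 is formed by two α′-alkylations anti to the isopropenyl group. Ring A is closed by RCM, and the C4 gem-dimethyl and C3 oxygen come from an epoxide opened by AlMe3.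
- Order: ring B (carvone), then C10, ring A (RCM), C4/C3, C9 (Claisen), chain coupling.

## Route

**Step 1**
Reactants: 1 (R)-(−)-carvone
Product: 2 trans-6-methylcarvone (Me anti to isopropenyl)
Conditions: LDA, THF, −78 °C; then MeI, −78 → 0 °C
Reagents that add atoms: iodomethane, CI
Why: The kinetic α′-enolate is alkylated anti to the C5 isopropenyl group (enolate alkylation), so the carvone C5 stereocentre controls the C6 (=C10) stereocentre.

**Step 2**
Reactants: 2
Product: 3 6-(but-3-enyl)-6-methylcarvone (Me cis, butenyl trans to isopropenyl)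
Conditions: LDA, THF, −78 °C; then 4-iodobut-1-ene, HMPA, −78 → 0 °C
Reagents that add atoms: 4-iodobut-1-ene, C=CCCI
Why: The second electrophile again enters anti to the C5 substituent, so Me becomes axial β (the natural C20) and the butenyl chain equatorial α; this sets the quaternary C10. It is the hindered alkylation flagged below.

**Step 3**
Reactants: 3
Product: 4 trans-fused bicyclic enone (ring A Δ3-4-methyl, ring B 8-methyl-Δ7-9-one)
Conditions: Hoveyda–Grubbs II (5 mol %), toluene, 0.005 M, 100 °C
Reagents that add atoms: none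
Why: Ring-closing metathesis joins the trans-diequatorial isopropenyl and butenyl arms into the six-membered ring A, leaving C5 and C10 untouched.

**Step 4**
Reactants: 4
Product: 5 Δ3,4-epoxide of 4 (epoxide configuration undefined)
Conditions: mCPBA, NaHCO3, CH2Cl2, 0 °C
Reagents that add atoms: mCPBA, O=C(OO)c1cccc(Cl)c1
Why: The electron-rich trisubstituted alkene is epoxidised in preference to the electron-poor enone. Both new stereocentres (C3, C4) are removed later, so their configuration is immaterial.

**Step 5**
Reactants: 5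
Product: 6 bis-epoxide (7,8-epoxy-9-ketone plus 3,4-epoxide)
Conditions: 30 % H2O2, NaOH, MeOH, 0 °C
Reagents that add atoms: hydrogen peroxide, OO
Why: Weitz–Scheffer nucleophilic epoxidation of the enone occurs anti to the angular methyl, giving the 7α,8α-epoxide.

**Step 6**
Reactants: 6
Product: 7 Δ8(9)-7α-ol with the 3,4-epoxide intact
Conditions: N2H4·H2O, AcOH (cat.), MeOH, 25–50 °C
Reagents that add atoms: none (N2 is lost)
Why: Wharton reaction. The hydrazone of the C9 ketone opens the epoxide and loses N2, moving oxygen from C9 to C7 and placing the alkene at C8=C9 (C9 becomes =CH).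

**Step 7**
Reactants: 7
Product: 8 Δ8(9)-7-ketone
Conditions: Dess–Martin periodinane, NaHCO3, CH2Cl2, 25 °C
Reagents that add atoms: none
Why: Oxidation of the allylic alcohol to the enone removes the C7 stereocentre so it can be reset from the β face.

**Step 8**
Reactants: 8
Product: 9 Δ8(9)-7β-ol
Conditions: NaBH4, CeCl3·7H2O, MeOH, −78 → 0 °C
Reagents that add atoms: none
Why: Luche reduction delivers a small hydride axially from the α face, giving the equatorial 7β-OH (analogous to 7-ketocholesterol reduction). This face sets the configuration of the Claisen step.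

**Step 9**
Reactants: 9
Product: 10 3-hydroxy-4,4-dimethyl-Δ8(9)-7β-ol (3-OH configuration immaterial)
Conditions: Me3Al (4 equiv), CH2Cl2, −78 → 0 °C
Reagents that add atoms: trimethylaluminium, C[Al](C)C
Why: AlMe3 opens the trisubstituted epoxide by delivering methyl to the tertiary C4, creating the gem-dimethyl centre and leaving a secondary C3 alcohol.

**Step 10 (key step)**
Reactants: 10
Product: 11 ethyl ester: 9β-(CH2CO2Et), Δ7, 3-OH
Conditions: MeC(OEt)3 (10 equiv), EtCO2H (cat.), toluene, 140 °C, sealed tube
Reagents that add atoms: triethyl orthoacetate, CCOC(C)(OCC)OCC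
Why: Johnson–Claisen [3,3] rearrangement is suprafacial. The C9–C11 bond forms on the same β face as the C7β–O bond, giving the equatorial C11 and 9α-H, and the alkene moves to Δ7(8). The free 3-OH is carried unprotected; any O-acetate or orthoester formed there is cleaved in Step 11.

**Step 11**
Reactants: 11
Product: 12 primary alcohol (C12-OH) with 3-OH
Conditions: LiAlH4, THF, 0 °C
Reagents that add atoms: none
Why: Ester reduction; alkene and stereocentres are unaffected.

**Step 12**
Reactants: 12
Product: 13 primary iodide with 3-OH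
Conditions: I2, PPh3, imidazole, CH2Cl2, 0 °C
Reagents that add atoms: iodine, II
Why: The Appel reaction converts the unhindered primary alcohol selectively; the neopentyl-type 3-OH is untouched.

**Step 13**
Reactants: 13
Product: 14 (3-oxo, C12 iodide; fragment X)
Conditions: Dess–Martin periodinane, NaHCO3, CH2Cl2, 25 °C
Reagents that add atoms: none
Why: Oxidation of the secondary alcohol to the C3 ketone tolerates the alkyl iodide and the trisubstituted alkene.

**Step 14**
Reactants: 15 ethyl (R)-2-hydroxy-4-phenylbutanoate
Product: 16 (R)-2-methyl-5-phenylpentane-2,3-diol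
Conditions: MeMgBr (4 equiv), THF, 0 °C
Reagents that add atoms: methylmagnesium bromide, C[Mg]Br
Why: Double Grignard addition converts the ester to the C(Me)2OH group (C22). The stereocentre C21 is not touched, so it stays (R).

**Step 15**
Reactants: 16
Product: 17 (R)-2,2,5,5-tetramethyl-4-(2-phenylethyl)-1,3-dioxolane
Conditions: 2,2-dimethoxypropane, PPTS, acetone, 25 °C
Reagents that add atoms: 2,2-dimethoxypropane, COC(C)(C)OC
Why: Acetonide protection of the vicinal diol.

**Step 16**
Reactants: 17
Product: 18 (R)-3-(2,2,5,5-tetramethyl-1,3-dioxolan-4-yl)propanoic acid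
Conditions: RuCl3 (3 mol %), NaIO4, EtOAc/MeCN/H2O, 25 °C
Reagents that add atoms: sodium periodate, [Na+].[O-]I(=O)(=O)=O
Why: RuO4 oxidises the phenyl ring to CO2H (the ipso carbon becomes C18). Acetonides survive these conditions.

**Step 17**
Reactants: 18
Product: 19 3-[(R)-dioxolanyl]propan-1-ol
Conditions: BH3·SMe2, THF, 0 °C → 25 °C
Reagents that add atoms: none
Why: Borane reduces the carboxylic acid chemoselectively.

**Step 18**
Reactants: 19
Product: 20 3-[(R)-dioxolanyl]propanal
Conditions: Dess–Martin periodinane, CH2Cl2, 25 °C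
Reagents that add atoms: none
Why: Mild oxidation; the aldehyde has no racemisable stereocentre nearby.

**Step 19**
Reactants: 20
Product: 21 (R)-4-(but-3-ynyl)-2,2,5,5-tetramethyl-1,3-dioxolane
Conditions: dimethyl (1-diazo-2-oxopropyl)phosphonate, K2CO3, MeOH, 25 °C
Reagents that add atoms: Ohira–Bestmann reagent, COP(=O)(OC)C(=[N+]=[N-])C(C)=O
Why: One-carbon homologation of the aldehyde to the terminal alkyne (C17≡C18).

**Step 20**
Reactants: 21
Product: 22 (E)-vinyl iodide, I–C17H=C18(Me)–C19H2…
Conditions: Me3Al, Cp2ZrCl2 (cat.), (CH2Cl)2, 0 °C → 25 °C; then I2, THF, −30 °C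
Reagents that add atoms: trimethylaluminium, C[Al](C)C; iodine, II
Why: Zr-catalysed syn-carboalumination puts Me on C18 and Al on C17, trans to the chain; iodinolysis gives the E-trisubstituted alkenyl iodide.

**Step 21**
Reactants: 23 4-(trimethylsilyl)but-3-yn-1-ol (commercial)
Product: 24 4-iodo-1-(trimethylsilyl)but-1-yne
Conditions: I2, PPh3, imidazole, Et2O/MeCN, 0 °C
Reagents that add atoms: iodine, II
Why: Appel conversion of the primary alcohol to the iodide.

**Step 22**
Reactants: 22, 24
Product: 25 TMS-enyne (C16–C17 bond)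
Conditions: (a) 24, Zn dust (1,2-dibromoethane/TMSCl activated), DMA, 50 °C; (b) 22, Pd(PPh3)4 (5 mol %), THF, 25 °C
Reagents that add atoms: none (Zn is not retained)
Why: Negishi coupling of the primary alkylzinc with the alkenyl iodide proceeds with retention of E geometry and keeps the TMS-alkyne and acetonide intact.

**Step 23**
Reactants: 25
Product: 26 terminal enyne
Conditions: K2CO3, MeOH, 25 °C
Reagents that add atoms: none
Why: Protodesilylation of the alkynyl TMS group.

**Step 24**
Reactants: 26
Product: 27 (E,E)-dienyl iodide (C13 iodide; fragment Y)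
Conditions: Me3Al, Cp2ZrCl2 (cat.), (CH2Cl)2, 0 °C → 25 °C; then I2, THF, −30 °C
Reagents that add atoms: trimethylaluminium, C[Al](C)C; iodine, II
Why: Carboalumination places Me on C14 and I on C13, giving the second E-trisubstituted alkene; the existing trisubstituted alkene is inert to Zr/Al.

**Step 25**
Reactants: 14, 27
Product: 28 acetonide-protected target
Conditions: (a) 14, Zn dust, DMA, 50 °C; (b) 27, Pd(dppf)Cl2 (5 mol %), THF, 25 °C
Reagents that add atoms: none
Why: sp3–sp2 Negishi coupling forms C12–C13 with retention of E geometry; the alkylzinc tolerates the C3 ketone and the Δ7 alkene.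

**Step 26**
Reactants: 28
Product: 29 target
Conditions: PPTS (0.2 equiv), MeOH/H2O 9:1, 50 °C
Reagents that add atoms: none
Why: Acetonide hydrolysis, which is easy because one oxygen is tertiary. Ketone and alkenes survive, and the C21 stereocentre is not affected.

## Compound list
1 | (R)-(−)-carvone | CC1=CC[C@H](CC1=O)C(=C)C | starting material
2 | trans-6-methylcarvone | CC1=CC[C@H]([C@H](C)C1=O)C(=C)C | intermediate
3 | 6-(but-3-enyl)-6-methylcarvone | CC1=CC[C@H]([C@](C)(CCC=C)C1=O)C(=C)C | intermediate
4 | trans-fused dienone (ring A Δ3, ring B Δ7-9-one) | CC1=CC[C@H]2C(C)=CCC[C@]2(C)C1=O | intermediate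
5 | 3,4-epoxide of 4 | CC1=CC[C@H]2C3(C)OC3CC[C@]2(C)C1=O | intermediate
6 | bis-epoxide | CC12OC1C[C@H]3C4(C)OC4CC[C@]3(C)C2=O | intermediate
7 | Δ8(9)-7α-ol, 3,4-epoxide | CC1=C[C@@]2(C)CCC3OC3(C)[C@@H]2C[C@H]1O | intermediate
8 | Δ8(9)-7-ketone, 3,4-epoxide | CC1=C[C@@]2(C)CCC3OC3(C)[C@@H]2CC1=O | intermediate
9 | Δ8(9)-7β-ol, 3,4-epoxide | CC1=C[C@@]2(C)CCC3OC3(C)[C@@H]2C[C@@H]1O | intermediate
10 | 3,7β-diol, 4,4-dimethyl | CC1=C[C@@]2(C)CCC(O)C(C)(C)[C@@H]2C[C@@H]1O | intermediate
11 | Claisen ester | CC1=CC[C@H]2C(C)(C)C(O)CC[C@]2(C)[C@H]1CC(=O)OCC | intermediate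
12 | C12 alcohol | CC1=CC[C@H]2C(C)(C)C(O)CC[C@]2(C)[C@H]1CCO | intermediate
13 | C12 iodide, 3-OH | CC1=CC[C@H]2C(C)(C)C(O)CC[C@]2(C)[C@H]1CCI | intermediate
14 | C12 iodide, 3-ketone | CC1=CC[C@H]2C(C)(C)C(=O)CC[C@]2(C)[C@H]1CCI | intermediate
15 | ethyl (R)-2-hydroxy-4-phenylbutanoate | CCOC(=O)[C@H](O)CCc1ccccc1 | starting material
16 | (R)-2-methyl-5-phenylpentane-2,3-diol | CC(C)(O)[C@H](O)CCc1ccccc1 | intermediate
17 | phenethyl acetonide | CC1(C)OC(C)(C)[C@@H](CCc2ccccc2)O1 | intermediate
18 | acid | CC1(C)OC(C)(C)[C@@H](CCC(=O)O)O1 | intermediate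
19 | alcohol | CC1(C)OC(C)(C)[C@@H](CCCO)O1 | intermediate
20 | aldehyde | CC1(C)OC(C)(C)[C@@H](CCC=O)O1 | intermediate
21 | terminal alkyne | CC1(C)OC(C)(C)[C@@H](CCC#C)O1 | intermediate
22 | (E)-vinyl iodide | I/C=C(\C)CC[C@H]1OC(C)(C)OC1(C)C | intermediate
23 | 4-(trimethylsilyl)but-3-yn-1-ol | C[Si](C)(C)C#CCCO | starting material
24 | 4-iodo-1-(trimethylsilyl)but-1-yne | C[Si](C)(C)C#CCCI | intermediate
25 | TMS-enyne | C[Si](C)(C)C#CCC/C=C(\C)CC[C@H]1OC(C)(C)OC1(C)C | intermediate
26 | terminal enyne | C#CCC/C=C(\C)CC[C@H]1OC(C)(C)OC1(C)C | intermediate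
27 | (E,E)-dienyl iodide | I/C=C(\C)CC/C=C(\C)CC[C@H]1OC(C)(C)OC1(C)C | intermediate
28 | acetonide-protected target | CC1=CC[C@H]2C(C)(C)C(=O)CC[C@]2(C)[C@H]1CC/C=C(\C)CC/C=C(\C)CC[C@H]3OC(C)(C)OC3(C)C | intermediate
29 | target | CC1=CC[C@H]2C(C)(C)C(=O)CC[C@]2(C)[C@H]1CC/C=C(\C)CC/C=C(\C)CC[C@@H](O)C(C)(C)O | target

**Total steps:** 26 (two convergent branches of 13 and 10 steps joined by the Negishi coupling).
**Longest linear sequence:** 15 (Steps 1–13, 25, 26).

**Three steps most likely to fail**
1. **Step 3 (RCM).** It must close a trisubstituted alkene from a hindered isopropenyl group next to a quaternary centre.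
   Fallback (different strategy): build ring A by Robinson-type intramolecular aldol. Alkylate in Step 2 with the ketal of 4-iodobutan-2-one instead. Complete the ring-B chemistry first, then convert the isopropenyl group to the C5 ketone. Close the enone by aldol condensation and reset the trans C5–H by Li/NH3, which is controlled by the already-fixed C10.
2. **Step 9 (AlMe3 opening of the 3,4-epoxide).** The methyl must be delivered to the hindered C4, syn to the axial C20 methyl, without Meinwald rearrangement.
   Fallback: Lewis-acid Meinwald rearrangement of the epoxide to the 4-methyl-3-ketone, then t-BuOK/MeI gem-dimethylation at C4.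
3. **Step 25 (sp3–sp2 Negishi coupling).** The alkylzinc and the alkenyl iodide are both hindered.
   Fallback: Suzuki–Miyaura coupling. Convert 14 to the terminal alkene via the selenoxide, hydroborate with 9-BBN, and couple the resulting alkyl-9-BBN with 27 under Pd(dppf)Cl2/Cs2CO3.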